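Assumption: the SMILES is read as (3R,4S), i.e. the tertiary hydroxyl and the aroyl group are cis on ring B.

**Retrosynthetic overview**
1. Target ⇐ tertiary O‑silyl, penta‑O‑benzyl tetralone (mild methanolysis, then hydrogenolysis).
2. Ring B (last ring formed) ⇐ α‑diazoketone: a Wolff 1,2‑shift moves the silyloxy carbon C3 onto the diazo carbon (new C2), and the ketene carbon (C1) is captured by ring A (C1–C8a bond).
3. Diazoketone ⇐ tertiary α‑silyloxy acid ⇐ catalytic enantioselective pyruvate aldol on the silyl enol ether of a deoxybenzoin (sets C3 and C4).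
4. Deoxybenzoin ⇐ Suzuki coupling of the ring A aryl boronate with the bromoacetyl ketone of ring C ⇐ Friedel–Crafts acylation of a benzylpyranone.
5. Pyranone ring (first ring formed) ⇐ arylacetic acid + acetoacetate dianion; both aryl units ⇐ resorcinol by C–H borylation. Ring order: rings A and C are resorcinol nuclei, then the pyranone, then ring B.

Abbreviations in names: ArA = 3,5‑bis(benzyloxy)phenyl; ArC = 2,4‑bis(benzyloxy)‑6‑{[4‑(benzyloxy)‑2‑oxo‑2H‑pyran‑6‑yl]methyl}phenyl; Bpin = 4,4,5,5‑tetramethyl‑1,3,2‑dioxaborolan‑2‑yl; TMS = trimethylsilyl.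

**Route**

Step 1
Reactants: 1 resorcinol
Product: 2 5‑(Bpin)benzene‑1,3‑diol
Conditions: HBpin (excess), [Ir(OMe)(cod)]2 (1.5 mol %), 4,4′‑di‑tert‑butyl‑2,2′‑bipyridine (3 mol %), THF, 80 °C; then MeOH
Reagents that add atoms: pinacolborane, B1OC(C)(C)C(C)(C)O1
Why: C–H borylation with [Ir(OMe)(cod)]2/bipyridine is sterically controlled, so after in‑situ O‑borylation of both hydroxyls only C5 reacts, and methanolysis returns the free diol.

Step 2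
Reactants: 2 5‑(Bpin)benzene‑1,3‑diol
Product: 3 boronate ArA–Bpin
Conditions: BnBr, K2CO3, DMF, rt
Reagents that add atoms: benzyl bromide, BrCc1ccccc1
Why: Williamson etherification of both phenols; the pinacol boronate tolerates carbonate base.

Step 3
Reactants: 3 boronate ArA–Bpin; 4 methyl bromoacetate
Product: 6 [3,5‑bis(benzyloxy)phenyl]acetic acid, via methyl ester 5 (not isolated)
Conditions: Pd(OAc)2 (3 mol %), P(o‑tol)3, K3PO4, THF–H2O, 40 °C; then LiOH, MeOH–H2O, rt; HCl work‑up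
Reagents that add atoms: lithium hydroxide, [Li+].[OH-]
Why: Suzuki–Miyaura coupling of the aryl boronate with the α‑bromo ester gives the arylacetate, which is saponified in the same pot.

Step 4
Reactants: 6 [3,5‑bis(benzyloxy)phenyl]acetic acid; 7 methyl acetoacetate
Product: 11 pyranone 4‑hydroxy‑6‑[3,5‑bis(benzyloxy)benzyl]‑2H‑pyran‑2‑one, via dianion 8 (not isolated), via acyl imidazole 9 (not isolated), via triketo ester 10 (not isolated)
Conditions: 6, CDI, THF, rt; added to 7 treated with NaH then n‑BuLi (THF, 0 °C) at −78 → 0 °C; aq HCl; then DBU (cat.), toluene, 110 °C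
Reagents that add atoms: none
Why: The acyl imidazole acylates the γ‑carbon of the acetoacetate dianion (Claisen‑type acylation), and DBU then closes the δ‑enol oxygen onto the ester to form the 4‑hydroxy‑2‑pyranone ring.

Step 5
Reactants: 11 pyranone 4‑hydroxy‑6‑[3,5‑bis(benzyloxy)benzyl]‑2H‑pyran‑2‑one
Product: 12 benzyl ether 4‑(benzyloxy)‑6‑[3,5‑bis(benzyloxy)benzyl]‑2H‑pyran‑2‑one
Conditions: BnBr, K2CO3, DMF, rt
Reagents that add atoms: benzyl bromide, BrCc1ccccc1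
Why: The vinylogous acid is alkylated on O4 (Williamson), masking it as a hydrogenolysable benzyl ether.

Step 6
Reactants: 12 benzyl ether 4‑(benzyloxy)‑6‑[3,5‑bis(benzyloxy)benzyl]‑2H‑pyran‑2‑one; 13 bromoacetic acid
Product: 15 bromo ketone 2‑bromo‑1‑ArC‑ethan‑1‑one, via mixed anhydride 14 (not isolated)
Conditions: TFAA, H3PO4 (cat.), CH2Cl2, 0 °C → rt
Reagents that add atoms: none
Why: Friedel–Crafts acylation through the mixed trifluoroacetic anhydride goes to the ring position ortho to the benzylic carbon and para to a benzyloxy group, and the acid has no arene of its own that could compete.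

Step 7
Reactants: 15 bromo ketone 2‑bromo‑1‑ArC‑ethan‑1‑one; 3 boronate ArA–Bpin
Product: 16 deoxybenzoin 2‑ArA‑1‑ArC‑ethan‑1‑one
Conditions: Pd(OAc)2 (5 mol %), P(o‑tol)3, K3PO4, THF–H2O, rt
Reagents that add atoms: none
Why: Suzuki–Miyaura coupling of the α‑bromo ketone with the aryl boronate makes the benzylic C–aryl bond without having to tell apart two equally electron‑rich arenes in an acylation.

Step 8
Reactants: 16 deoxybenzoin 2‑ArA‑1‑ArC‑ethan‑1‑one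
Product: 17 silyl enol ether trimethyl{[(1Z)‑2‑ArA‑1‑ArC‑ethenyl]oxy}silane
Conditions: TMSOTf, Et3N, CH2Cl2, 0 °C
Reagents that add atoms: trimethylsilyl trifluoromethanesulfonate, C[Si](C)(C)OS(=O)(=O)C(F)(F)F
Why: Soft enolisation of the only enolisable ketone gives the Z silyl enol ether, with the bulky ArC group trans to ArA.

Step 9
Reactants: 17 silyl enol ether trimethyl{[(1Z)‑2‑ArA‑1‑ArC‑ethenyl]oxy}silane; 18 methyl pyruvate
Product: 19 methyl (2S,3S)‑3‑ArA‑4‑ArC‑2‑methyl‑4‑oxo‑2‑[(trimethylsilyl)oxy]butanoate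
Conditions: [Cu((S,S)‑tBu‑box)](OTf)2 (10 mol %), THF, −78 °C; non‑aqueous work‑up
Reagents that add atoms: none
Why: Evans‑type Mukaiyama aldol in which pyruvate chelates divalent copper in the tBu‑box complex so that one ketone face is shielded, giving the (2S) tertiary carbinol (C3 of the target) and the syn relationship to the adjacent CH (C4 of the target), with silyl transfer to the new alkoxide.

Step 10
Reactants: 19 methyl (2S,3S)‑3‑ArA‑4‑ArC‑2‑methyl‑4‑oxo‑2‑[(trimethylsilyl)oxy]butanoate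
Product: 20 (2S,3S)‑3‑ArA‑4‑ArC‑2‑methyl‑4‑oxo‑2‑[(trimethylsilyl)oxy]butanoic acid
Conditions: Me3SnOH, 1,2‑dichloroethane, 70 °C; brief cold dilute HCl work‑up
Reagents that add atoms: trimethyltin hydroxide, C[Sn](C)(C)O
Why: Me3SnOH cleaves the hindered methyl ester under near‑neutral conditions that should spare the silyl ether, the pyranone and the α‑aryl ketone stereocentre.

Step 11
Reactants: 20 (2S,3S)‑3‑ArA‑4‑ArC‑2‑methyl‑4‑oxo‑2‑[(trimethylsilyl)oxy]butanoic acid; 21 (trimethylsilyl)diazomethane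
Product: 23 diazoketone (3S,4S)‑4‑ArA‑5‑ArC‑1‑diazo‑3‑methyl‑3‑[(trimethylsilyl)oxy]pentane‑2,5‑dione, via acid chloride 22 (not isolated)
Conditions: 1‑chloro‑N,N,2‑trimethylprop‑1‑en‑1‑amine, CH2Cl2, 0 °C; then 21, Et3N, MeCN–THF, 0 °C; aq NaHCO3
Reagents that add atoms: none
Why: Neutral acid chloride formation followed by C‑acylation of the diazoalkane (first stage of an Arndt–Eistert homologation); the quaternary α‑carbon rules out ketene formation from the acid chloride.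

Step 12
Reactants: 23 diazoketone (3S,4S)‑4‑ArA‑5‑ArC‑1‑diazo‑3‑methyl‑3‑[(trimethylsilyl)oxy]pentane‑2,5‑dione
Product: 25 tetralone (3R,4S)‑4‑(ArC‑carbonyl)‑6,8‑bis(benzyloxy)‑3‑methyl‑3‑[(trimethylsilyl)oxy]‑3,4‑dihydronaphthalen‑1(2H)‑one, via ketene 24 (not isolated)
Conditions: hν (390 nm LED), toluene, −30 °C; then Sc(OTf)3 (10 mol %), −30 → 0 °C
Reagents that add atoms: none
Why: Proposed new method: a light‑induced Wolff rearrangement, in which the fully substituted silyloxy carbon (C3) shifts 1,2 with retention from the acyl carbon to the diazo carbon as N2 leaves, gives an alkyl ketene whose carbonyl carbon, activated by Sc(OTf)3, is attacked by the ortho carbon of the electron‑rich ring A (ortho and para to benzyloxy groups, six‑membered closure) and then tautomerises, so that C2 is inserted, the C1–C8a bond and ring B are formed and both stereocentres are kept; the closest known reactions are the Arndt–Eistert/Wolff homologation with heteroatom capture of the ketene and Lewis‑acid intramolecular Friedel–Crafts acylation.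

Step 13
Reactants: 25 tetralone (3R,4S)‑4‑(ArC‑carbonyl)‑6,8‑bis(benzyloxy)‑3‑methyl‑3‑[(trimethylsilyl)oxy]‑3,4‑dihydronaphthalen‑1(2H)‑one
Product: 27 (3R,4S)‑4‑{2,4‑dihydroxy‑6‑[(4‑hydroxy‑2‑oxo‑2H‑pyran‑6‑yl)methyl]benzoyl}‑3,6,8‑trihydroxy‑3‑methyl‑3,4‑dihydronaphthalen‑1(2H)‑one, via pentabenzyl ether 26 (not isolated)
Conditions: PPTS (cat.), MeOH–CH2Cl2, 0 °C; then H2 (1 atm), Pd/C, EtOAc–MeOH, rt
Reagents that add atoms: none
Why: Mild acid methanolysis removes the tertiary silyl ether and hydrogenolysis over Pd/C cleaves the five benzyl ethers under neutral conditions that avoid retro‑aldol cleavage or dehydration of the β‑hydroxy ketone.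

**Compound list**
1 | resorcinol (benzene‑1,3‑diol) | Oc1cccc(O)c1 | starting material
2 | 5‑(4,4,5,5‑tetramethyl‑1,3,2‑dioxaborolan‑2‑yl)benzene‑1,3‑diol | CC1(C)OB(OC1(C)C)c1cc(O)cc(O)c1 | intermediate
3 | 2‑[3,5‑bis(benzyloxy)phenyl]‑4,4,5,5‑tetramethyl‑1,3,2‑dioxaborolane | CC1(C)OB(OC1(C)C)c1cc(OCc2ccccc2)cc(OCc2ccccc2)c1 | intermediate
4 | methyl bromoacetate | COC(=O)CBr | starting material
5 | methyl [3,5‑bis(benzyloxy)phenyl]acetate | COC(=O)Cc1cc(OCc2ccccc2)cc(OCc2ccccc2)c1 | intermediate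
6 | [3,5‑bis(benzyloxy)phenyl]acetic acid | OC(=O)Cc1cc(OCc2ccccc2)cc(OCc2ccccc2)c1 | intermediate
7 | methyl acetoacetate | COC(=O)CC(C)=O | starting material
8 | sodium lithium dianion of methyl acetoacetate | COC(=O)[CH-]C(=O)[CH2-].[Na+].[Li+] | intermediate
9 | 1‑{[3,5‑bis(benzyloxy)phenyl]acetyl}‑1H‑imidazole | O=C(Cc1cc(OCc2ccccc2)cc(OCc2ccccc2)c1)n1ccnc1 | intermediate
10 | methyl 6‑[3,5‑bis(benzyloxy)phenyl]‑3,5‑dioxohexanoate | COC(=O)CC(=O)CC(=O)Cc1cc(OCc2ccccc2)cc(OCc2ccccc2)c1 | intermediate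
11 | 4‑hydroxy‑6‑[3,5‑bis(benzyloxy)benzyl]‑2H‑pyran‑2‑one | O=c1cc(O)cc(Cc2cc(OCc3ccccc3)cc(OCc3ccccc3)c2)o1 | intermediate
12 | 4‑(benzyloxy)‑6‑[3,5‑bis(benzyloxy)benzyl]‑2H‑pyran‑2‑one | O=c1cc(OCc2ccccc2)cc(Cc2cc(OCc3ccccc3)cc(OCc3ccccc3)c2)o1 | intermediate
13 | bromoacetic acid | OC(=O)CBr | starting material
14 | bromoacetic trifluoroacetic anhydride | O=C(CBr)OC(=O)C(F)(F)F | intermediate
15 | 4‑(benzyloxy)‑6‑{[3,5‑bis(benzyloxy)‑2‑(bromoacetyl)phenyl]methyl}‑2H‑pyran‑2‑one (2‑bromo‑1‑ArC‑ethan‑1‑one) | O=C(CBr)c1c(OCc2ccccc2)cc(OCc2ccccc2)cc1Cc1cc(OCc2ccccc2)cc(=O)o1 | intermediate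
16 | 1‑{2,4‑bis(benzyloxy)‑6‑[(4‑(benzyloxy)‑2‑oxo‑2H‑pyran‑6‑yl)methyl]phenyl}‑2‑[3,5‑bis(benzyloxy)phenyl]ethan‑1‑one | O=C(Cc1cc(OCc2ccccc2)cc(OCc2ccccc2)c1)c1c(OCc2ccccc2)cc(OCc2ccccc2)cc1Cc1cc(OCc2ccccc2)cc(=O)o1 | intermediate
17 | trimethyl{[(1Z)‑2‑ArA‑1‑ArC‑ethenyl]oxy}silane | C[Si](C)(C)O/C(=C\c1cc(OCc2ccccc2)cc(OCc2ccccc2)c1)c1c(OCc2ccccc2)cc(OCc2ccccc2)cc1Cc1cc(OCc2ccccc2)cc(=O)o1 | intermediate
18 | methyl pyruvate | COC(=O)C(C)=O | starting material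
19 | methyl (2S,3S)‑3‑ArA‑4‑ArC‑2‑methyl‑4‑oxo‑2‑[(trimethylsilyl)oxy]butanoate | COC(=O)[C@@](C)(O[Si](C)(C)C)[C@H](c1cc(OCc2ccccc2)cc(OCc2ccccc2)c1)C(=O)c1c(OCc2ccccc2)cc(OCc2ccccc2)cc1Cc1cc(OCc2ccccc2)cc(=O)o1 | intermediate
20 | (2S,3S)‑3‑ArA‑4‑ArC‑2‑methyl‑4‑oxo‑2‑[(trimethylsilyl)oxy]butanoic acid | OC(=O)[C@@](C)(O[Si](C)(C)C)[C@H](c1cc(OCc2ccccc2)cc(OCc2ccccc2)c1)C(=O)c1c(OCc2ccccc2)cc(OCc2ccccc2)cc1Cc1cc(OCc2ccccc2)cc(=O)o1 | intermediate
21 | (trimethylsilyl)diazomethane | C[Si](C)(C)C=[N+]=[N-] | starting material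
22 | (2S,3S)‑3‑ArA‑4‑ArC‑2‑methyl‑4‑oxo‑2‑[(trimethylsilyl)oxy]butanoyl chloride | ClC(=O)[C@@](C)(O[Si](C)(C)C)[C@H](c1cc(OCc2ccccc2)cc(OCc2ccccc2)c1)C(=O)c1c(OCc2ccccc2)cc(OCc2ccccc2)cc1Cc1cc(OCc2ccccc2)cc(=O)o1 | intermediate
23 | (3S,4S)‑4‑ArA‑5‑ArC‑1‑diazo‑3‑methyl‑3‑[(trimethylsilyl)oxy]pentane‑2,5‑dione | [N-]=[N+]=CC(=O)[C@@](C)(O[Si](C)(C)C)[C@H](c1cc(OCc2ccccc2)cc(OCc2ccccc2)c1)C(=O)c1c(OCc2ccccc2)cc(OCc2ccccc2)cc1Cc1cc(OCc2ccccc2)cc(=O)o1 | intermediate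
24 | (3R,4S)‑4‑ArA‑5‑ArC‑3‑methyl‑3‑[(trimethylsilyl)oxy]pent‑1‑ene‑1,5‑dione (ketene) | O=C=C[C@@](C)(O[Si](C)(C)C)[C@H](c1cc(OCc2ccccc2)cc(OCc2ccccc2)c1)C(=O)c1c(OCc2ccccc2)cc(OCc2ccccc2)cc1Cc1cc(OCc2ccccc2)cc(=O)o1 | intermediate
25 | (3R,4S)‑4‑(ArC‑carbonyl)‑6,8‑bis(benzyloxy)‑3‑methyl‑3‑[(trimethylsilyl)oxy]‑3,4‑dihydronaphthalen‑1(2H)‑one | C[C@@]1(O[Si](C)(C)C)CC(=O)c2c(OCc3ccccc3)cc(OCc3ccccc3)cc2[C@@H]1C(=O)c1c(OCc2ccccc2)cc(OCc2ccccc2)cc1Cc1cc(OCc2ccccc2)cc(=O)o1 | intermediate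
26 | (3R,4S)‑4‑(ArC‑carbonyl)‑6,8‑bis(benzyloxy)‑3‑hydroxy‑3‑methyl‑3,4‑dihydronaphthalen‑1(2H)‑one | C[C@@]1(O)CC(=O)c2c(OCc3ccccc3)cc(OCc3ccccc3)cc2[C@@H]1C(=O)c1c(OCc2ccccc2)cc(OCc2ccccc2)cc1Cc1cc(OCc2ccccc2)cc(=O)o1 | intermediate
27 | (3R,4S)‑4‑{2,4‑dihydroxy‑6‑[(4‑hydroxy‑2‑oxo‑2H‑pyran‑6‑yl)methyl]benzoyl}‑3,6,8‑trihydroxy‑3‑methyl‑3,4‑dihydronaphthalen‑1(2H)‑one | C[C@@]1(O)CC(=O)c2c(O)cc(O)cc2[C@@H]1C(=O)c1c(O)cc(O)cc1Cc1cc(O)cc(=O)o1 | target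

**Totals and risks**
Total step count: 13. Longest linear sequence: 13 (1 → 2 → 3 → 6 → 11 → 12 → 15 → 16 → 17 → 19 → 20 → 23 → 25 → 27).

Three steps most likely to fail:

Step 7, the Suzuki coupling of the α‑bromo ketone, may suffer reduction or base‑induced side reactions of 15. The fallback sets out from 12: Friedel–Crafts acetylation (Ac2O, Sc(OTf)3 cat., MeNO2) gives methyl ketone F1. Separately, 3 is bromodeboronated (CuBr2, MeOH–H2O, 80 °C) to aryl bromide F2. Ketone α‑arylation of F1 with F2 (Pd2(dba)3, Xantphos, K3PO4, toluene, 80 °C) then gives 16, where the route is rejoined.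

Step 9, the catalytic asymmetric aldol, uses a hindered α‑aryl enol silane for which reactivity and selectivity are uncertain. The fallback sets out from 17 and 18: the achiral complex of Cu(OTf)2 and 2,2′‑bipyridine gives racemic syn silyl ether F3, which Me3SnOH converts to racemic acid F4. Classical resolution with 1‑phenylethylamine (whichever enantiomer crystallises the wanted acid) gives ammonium salt F5, and acidification of F5 returns the route at 20.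

Step 12, the proposed Wolff shift with Friedel–Crafts capture of the ketene, is new; the ketene may oligomerise or the arene may not intercept it. The known‑chemistry fallback sets out from 23: Wolff rearrangement in wet THF (PhCO2Ag cat., Et3N, THF–H2O, sonication; Arndt–Eistert homologation) gives homologous acid F6. TFAA in CH2Cl2 at 0 °C converts it to mixed anhydride F7, which closes ring B by intramolecular Friedel–Crafts acylation and returns the route at 25.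

Further compounds
F1 | step 7 | 1‑{2,4‑bis(benzyloxy)‑6‑[(4‑(benzyloxy)‑2‑oxo‑2H‑pyran‑6‑yl)methyl]phenyl}ethan‑1‑one | CC(=O)c1c(OCc2ccccc2)cc(OCc2ccccc2)cc1Cc1cc(OCc2ccccc2)cc(=O)o1
F2 | step 7 | 1,3‑bis(benzyloxy)‑5‑bromobenzene | Brc1cc(OCc2ccccc2)cc(OCc2ccccc2)c1
F3 | step 9 | racemic syn methyl 3‑ArA‑4‑ArC‑2‑methyl‑4‑oxo‑2‑[(trimethylsilyl)oxy]butanoate | COC(=O)C(C)(O[Si](C)(C)C)C(c1cc(OCc2ccccc2)cc(OCc2ccccc2)c1)C(=O)c1c(OCc2ccccc2)cc(OCc2ccccc2)cc1Cc1cc(OCc2ccccc2)cc(=O)o1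
F4 | step 9 | racemic syn 3‑ArA‑4‑ArC‑2‑methyl‑4‑oxo‑2‑[(trimethylsilyl)oxy]butanoic acid | OC(=O)C(C)(O[Si](C)(C)C)C(c1cc(OCc2ccccc2)cc(OCc2ccccc2)c1)C(=O)c1c(OCc2ccccc2)cc(OCc2ccccc2)cc1Cc1cc(OCc2ccccc2)cc(=O)o1
F5 | step 9 | 1‑phenylethylammonium (2S,3S)‑3‑ArA‑4‑ArC‑2‑methyl‑4‑oxo‑2‑[(trimethylsilyl)oxy]butanoate (the SMILES omits the configuration of the amine) | [O-]C(=O)[C@@](C)(O[Si](C)(C)C)[C@H](c1cc(OCc2ccccc2)cc(OCc2ccccc2)c1)C(=O)c1c(OCc2ccccc2)cc(OCc2ccccc2)cc1Cc1cc(OCc2ccccc2)cc(=O)o1.CC([NH3+])c1ccccc1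
F6 | step 12 | (3R,4S)‑4‑ArA‑5‑ArC‑3‑methyl‑5‑oxo‑3‑[(trimethylsilyl)oxy]pentanoic acid | OC(=O)C[C@@](C)(O[Si](C)(C)C)[C@H](c1cc(OCc2ccccc2)cc(OCc2ccccc2)c1)C(=O)c1c(OCc2ccccc2)cc(OCc2ccccc2)cc1Cc1cc(OCc2ccccc2)cc(=O)o1
F7 | step 12 | (3R,4S)‑4‑ArA‑5‑ArC‑3‑methyl‑5‑oxo‑3‑[(trimethylsilyl)oxy]pentanoic trifluoroacetic anhydride | O=C(OC(=O)C(F)(F)F)C[C@@](C)(O[Si](C)(C)C)[C@H](c1cc(OCc2ccccc2)cc(OCc2ccccc2)c1)C(=O)c1c(OCc2ccccc2)cc(OCc2ccccc2)cc1Cc1cc(OCc2ccccc2)cc(=O)o1
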